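**Retrosynthetic overview**
1. The target is a (2R)-flavanone: benzo ring A fused to dihydropyranone ring C, with 4-hydroxyphenyl ring B at C2 and a CH2 link from C6 to 2-hydroxyphenyl ring D. The three phenols are unmasked last from acetates.
2. C2–C1' is cut next (asymmetric Hayashi–Miyaura 1,4-addition to a chromone). The heat- and base-labile C2 stereocentre is therefore made only after all forcing chemistry, and that same step consumes the chromone C2=C3 bond.
3. C6–CH2 is cut as the biomimetic event: ring A of 5-hydroxy-7-methoxychromone acts as carbon nucleophile and captures the o-quinone methide released from 2-hydroxybenzyl alcohol.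
4. Enabling feature: CH2–C1''–C2''(OH) of ring D is the retron of an o-quinone methide. C6 is the α-carbon of the chelated enol O5–H···O4=C4 and the only open position ortho to the only free hydroxyl of ring A (O7 methylated, C4a quaternary, C8 para), so an O5–Zn–O2'' bridge can hand CH2 only to C6.
5. Ring order: rings A and C are bought together as 5,7-dihydroxychromone, ring D enters in step 2 and ring B in step 4. No ring is built de novo; ring C only passes from pyranone to dihydropyranone.

Key step: step 2

Assumption: the rhodium/(R)-biaryl-bisphosphine catalyst is taken to induce on the chromone as it does on 2-cyclohexenone ((R)-ligand gives the (R)-β-aryl ketone, which maps onto 2R here); the sign of rotation of the product checks this, and the (S)-ligand is equally accessible.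

Step 1
Reactants: 1 5,7-dihydroxy-4H-chromen-4-one (5,7-dihydroxychromone)
Product: 2 5-hydroxy-7-methoxy-4H-chromen-4-one
Conditions: MeI (1.1 equiv), K2CO3 (1.1 equiv), acetone, reflux
Reagents that add atoms: methyl iodide, CI
Why: Williamson etherification in which the 7-OH, a vinylogous carboxylic acid para to C4=O, is deprotonated and methylated while the 5-OH stays locked in its hydrogen bond to O4, the classical selectivity of 5,7-dihydroxychromones and flavones toward one equivalent of base and alkyl halide.

Step 2
Reactants: 2 5-hydroxy-7-methoxy-4H-chromen-4-one, 3 2-hydroxybenzyl alcohol (saligenin)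
Product: 6 5-hydroxy-6-(2-hydroxybenzyl)-7-methoxy-4H-chromen-4-one, via o-quinone methide 4 (not isolated), via ring-A dienone 5 (not isolated)
Conditions: ZnCl2 (anhydrous, 1.5 equiv), 1,4-dioxane, 100 °C, 3 (0.8 equiv) added slowly by syringe pump
Reagents that add atoms: none
Why: ZnCl2 binds the O5/O4 chelate of 2 as a chlorozinc phenoxide and also the two oxygens of 3, ionises the benzylic C–O bond and releases o-quinone methide 4 inside the same coordination sphere; C6, the α-carbon of the zinc-bound C5 enolate of ring A, then adds to the exocyclic CH2 in a vinylogous Michael (Friedel–Crafts type) step that re-aromatises ring D, and dienone 5 tautomerises to 6, so that water is the only by-product. The closest known reaction types are the ZnCl2-mediated C-(2-hydroxybenzyl)ation of 5,7-dihydroxyflavanones with 2-hydroxybenzyl alcohol and the divalent-metal "high-ortho" condensation of phenols with saligenin, and the step mirrors the presumed biosynthetic capture of an o-quinone methide by a flavonoid ring A. No ring is closed and no stereocentre is formed. The step needs C6 over C8, C over O and mono over poly: O7 is methylated, so O5–H is the only ring-A hydroxyl that can bind zinc or relay a proton, its second ortho carbon C4a is quaternary, and C8 lies para and outside the reach of the O5–Zn–O2'' bridge, in line with the ortho-to-OH halogenation of 2-hydroxy-4,6-dialkoxyaryl ketones. O-Alkylation should be reversible under the conditions (the aryl 2-hydroxybenzyl ether re-ionises to 4) whereas C–C bond formation is not, and slow addition of a deficit of 3 keeps the stationary concentration of 4 low, which limits a second benzylation and the self-condensation of 3. In one operation, without halide, organometal or protecting group, the step completes the pentasubstituted ring A, the diarylmethane and ring D from two unfunctionalised partners, and the achiral chromone level of ring C lets it run hot without any stereocentre at stake.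

Step 3
Reactants: 6 5-hydroxy-6-(2-hydroxybenzyl)-7-methoxy-4H-chromen-4-one
Product: 7 2-[(5-acetoxy-7-methoxy-4-oxo-4H-chromen-6-yl)methyl]phenyl acetate (5,2''-diacetate of 6)
Conditions: Ac2O (4 equiv), pyridine, DMAP (cat.), CH2Cl2, rt
Reagents that add atoms: acetic anhydride, CC(=O)OC(C)=O
Why: DMAP-catalysed O-acylation of both phenols (the chelated 5-OH included) removes the acidic protons ahead of the rhodium step, and the 5-acetate replaces a strongly donating chelated hydroxyl by a weaker donor and so raises the electrophilicity of C2.

Step 4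
Reactants: 7 2-[(5-acetoxy-7-methoxy-4-oxo-4H-chromen-6-yl)methyl]phenyl acetate, 8 4-acetoxyphenylboronic acid
Product: 9 (2R)-5-acetoxy-6-(2-acetoxybenzyl)-2-(4-acetoxyphenyl)-7-methoxy-2,3-dihydro-4H-chromen-4-one (triacetate of the target)
Conditions: [Rh(OH)(cod)]2 (2.5 mol %), (R)-MeO-F12-BIPHEP [(R)-2,2'-bis[bis(3,4,5-trifluorophenyl)phosphino]-6,6'-dimethoxy-1,1'-biphenyl] (5.5 mol %), 8 (2 equiv), CH2Cl2/H2O (10:1), rt
Reagents that add atoms: none
Why: Hayashi–Miyaura asymmetric 1,4-addition in which transmetalation gives an aryl complex of monovalent rhodium that inserts C2=C3 of the chromone, the C2-symmetric (R)-bisphosphine blocks one face so that the aryl group reaches the face leading to 2R, and the electron-poor ligand makes insertion and hydrolysis of the oxa-π-allyl rhodium enolate fast enough to outrun β-aryloxide elimination and 1,2-addition to the product ketone, as known for chromones including 5,7-dioxygenated ones.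

Step 5
Reactants: 9 (2R)-5-acetoxy-6-(2-acetoxybenzyl)-2-(4-acetoxyphenyl)-7-methoxy-2,3-dihydro-4H-chromen-4-one
Product: 10 (+)-methylphelligrin A, (2R)-5-hydroxy-6-(2-hydroxybenzyl)-2-(4-hydroxyphenyl)-7-methoxy-2,3-dihydro-4H-chromen-4-one
Conditions: HCl (1.25 M in MeOH), 0 °C to rt
Reagents that add atoms: none
Why: Acid-catalysed transesterification of the three aryl acetates by methanol generates neither a phenoxide nor an enolate, so the retro-oxa-Michael opening of ring C that racemises 4'-hydroxyflavanones under basic conditions is not triggered and C2 should keep its R configuration.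

**Compound list**
1 | 5,7-dihydroxy-4H-chromen-4-one | O=C1C=COc2cc(O)cc(O)c12 | starting material
2 | 5-hydroxy-7-methoxy-4H-chromen-4-one | COc1cc(O)c2C(=O)C=COc2c1 | intermediate
3 | 2-hydroxybenzyl alcohol | OCc1ccccc1O | starting material
4 | o-quinone methide (6-methylidenecyclohexa-2,4-dien-1-one) | C=C1C=CC=CC1=O | intermediate
5 | 6-(2-hydroxybenzyl)-7-methoxy-6H-chromene-4,5-dione (ring-A dienone, C6 sp3, transient and not configured) | COC1=CC2=C(C(=O)C=CO2)C(=O)C1Cc1ccccc1O | intermediate
6 | 5-hydroxy-6-(2-hydroxybenzyl)-7-methoxy-4H-chromen-4-one | COc1cc2OC=CC(=O)c2c(O)c1Cc1ccccc1O | intermediate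
7 | 2-[(5-acetoxy-7-methoxy-4-oxo-4H-chromen-6-yl)methyl]phenyl acetate | COc1cc2OC=CC(=O)c2c(OC(C)=O)c1Cc1ccccc1OC(C)=O | intermediate
8 | 4-acetoxyphenylboronic acid | CC(=O)Oc1ccc(cc1)B(O)O | starting material
9 | (2R)-5-acetoxy-6-(2-acetoxybenzyl)-2-(4-acetoxyphenyl)-7-methoxy-2,3-dihydro-4H-chromen-4-one | COc1cc2c(c(OC(C)=O)c1Cc1ccccc1OC(C)=O)C(=O)C[C@H](c1ccc(OC(C)=O)cc1)O2 | intermediate
10 | (+)-methylphelligrin A, (2R)-5-hydroxy-6-(2-hydroxybenzyl)-2-(4-hydroxyphenyl)-7-methoxy-2,3-dihydro-4H-chromen-4-one | COc1cc2c(c(O)c1Cc1ccccc1O)C(=O)C[C@H](c1ccc(O)cc1)O2 | target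

Total step count: 5. Longest linear sequence: 5 steps (1, 2, 6, 7, 9, 10).

**Steps most likely to fail**

First, step 2.
- **What may go wrong:** ring A may attack through C8 instead of C6. The product may be benzylated again on ring D or at C8. Saligenin may self-condense faster than it is captured.
- **Fallback:** it sets out from 2 and comes back at 7, replacing template-controlled C–H substitution by a halogen-defined cross-coupling of the same C6–CH2 bond.
- Iodination of 2 with N-iodosuccinimide in DMF at rt, directed ortho to the free 5-OH, should give 5-hydroxy-6-iodo-7-methoxy-4H-chromen-4-one F1.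
- Acetylation (Ac2O, pyridine, rt) should give 5-acetoxy-6-iodo-7-methoxy-4H-chromen-4-one F2.
- Zinc insertion (Zn dust, LiCl, THF, rt) into commercial 2-(chloromethyl)phenyl acetate (CC(=O)Oc1ccccc1CCl) should give (2-acetoxybenzyl)zinc chloride F3, which is used at once.
- Negishi coupling of F2 and F3 (Pd(OAc)2, SPhos, THF, rt) should deliver 7.

Second, step 4.
- **What may go wrong:** insertion into the electron-rich chromone may be slow. β-Aryloxide elimination from the rhodium enolate may open ring C. Facial selectivity may be poor, and each of these lowers conversion or enantiopurity.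
- **Fallback:** it sets out from 7 (with 8) and comes back at 9, replacing asymmetric catalysis by racemic synthesis and resolution.
- Conjugate addition under an achiral cationic catalyst of divalent palladium (Pd(OCOCF3)2, 2,2'-bipyridine, aqueous AcOH/THF, 60 °C) should give racemic 5-acetoxy-6-(2-acetoxybenzyl)-2-(4-acetoxyphenyl)-7-methoxy-2,3-dihydro-4H-chromen-4-one F4.
- Preparative chromatography on an amylose tris(3,5-dimethylphenylcarbamate) phase separates 9 from its mirror image, the (2S)-triacetate F5.

Third, step 5.
- **What may go wrong:** ring C may open reversibly once the 4'-OH is free, causing partial racemisation. The hindered 5- and 2''-acetates may cleave incompletely, which would force longer or warmer acid treatment.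
- **Fallback:** it sets out from 6 and comes back at 10, changing the protecting-group logic to ethers that leave under neutral hydrogenolysis.
- Benzylation of 6 (BnBr, K2CO3, DMF, 70 °C) should give 5-(benzyloxy)-6-[2-(benzyloxy)benzyl]-7-methoxy-4H-chromen-4-one F6.
- The rhodium-catalysed addition of step 4, run with commercial 4-(benzyloxy)phenylboronic acid, should give (2R)-5-(benzyloxy)-6-[2-(benzyloxy)benzyl]-2-[4-(benzyloxy)phenyl]-7-methoxy-2,3-dihydro-4H-chromen-4-one F7.
- Hydrogenolysis (H2, 1 atm, Pd/C, EtOAc, rt, stopped at full debenzylation) should give 10.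

**Further compounds**
F1 | step 2 | 5-hydroxy-6-iodo-7-methoxy-4H-chromen-4-one | COc1cc2OC=CC(=O)c2c(O)c1I
F2 | step 2 | 5-acetoxy-6-iodo-7-methoxy-4H-chromen-4-one | COc1cc2OC=CC(=O)c2c(OC(C)=O)c1I
F3 | step 2 | (2-acetoxybenzyl)zinc chloride | CC(=O)Oc1ccccc1C[Zn]Cl
F4 | step 4 | racemic 5-acetoxy-6-(2-acetoxybenzyl)-2-(4-acetoxyphenyl)-7-methoxy-2,3-dihydro-4H-chromen-4-one | COc1cc2c(c(OC(C)=O)c1Cc1ccccc1OC(C)=O)C(=O)CC(c1ccc(OC(C)=O)cc1)O2
F5 | step 4 | (2S)-5-acetoxy-6-(2-acetoxybenzyl)-2-(4-acetoxyphenyl)-7-methoxy-2,3-dihydro-4H-chromen-4-one | COc1cc2c(c(OC(C)=O)c1Cc1ccccc1OC(C)=O)C(=O)C[C@@H](c1ccc(OC(C)=O)cc1)O2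
F6 | step 5 | 5-(benzyloxy)-6-[2-(benzyloxy)benzyl]-7-methoxy-4H-chromen-4-one | COc1cc2OC=CC(=O)c2c(OCc2ccccc2)c1Cc1ccccc1OCc1ccccc1
F7 | step 5 | (2R)-5-(benzyloxy)-6-[2-(benzyloxy)benzyl]-2-[4-(benzyloxy)phenyl]-7-methoxy-2,3-dihydro-4H-chromen-4-one | COc1cc2c(c(OCc3ccccc3)c1Cc1ccccc1OCc1ccccc1)C(=O)C[C@H](c1ccc(OCc3ccccc3)cc1)O2
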